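## Retrosynthetic overview

- The target comes from hydrogenolysis of the two benzyl ethers of the fully assembled keto acetate (last step).
- Key disconnection C6–C7, α to the ketone: 1-bromoheptan-2-one serves as an enolonium (a2) equivalent and meets the C6 alkylborane made in the flask by hydroboration of a C1–C6 alkenyl acetate. A ketone α-carbon is joined to an alkyl–metal carbon, two centres that are both nucleophilic by nature.
- The alkenyl acetate comes from allyl Grignard opening (C3–C4) of an (S)-arylmethyl oxirane, with acetylation of the alkoxide in the same flask. The oxirane comes from the aryl Grignard reagent and (S)-epichlorohydrin, which supplies the only stereocentre.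
- The bromoketone comes from hexanoyl chloride through its diazoketone.
- Rings: the benzene ring is bought. The only ring formed is the transient oxirane (step 1), opened again in step 2.

Assumption: 1-bromo-3,5-bis(benzyloxy)benzene is taken as a catalogue compound.

## Route

Step 1
Reactants: 1 1-bromo-3,5-bis(benzyloxy)benzene; 2 (S)-epichlorohydrin
Product: 6 (S)-2-[3,5-bis(benzyloxy)benzyl]oxirane, via aryl Grignard reagent 3 (not isolated), via bromomagnesium chloroalkoxide 4 (not isolated), via chlorohydrin 5 (not isolated)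
Conditions: Mg turnings (I2 crystal), THF, 40 °C; then 2 (1.2 equiv), CuI (10 mol %), −40 → 0 °C; cold 1 M HCl quench; crude 5, 2 M aq NaOH, THF, rt
Reagents that add atoms: none
Why: Copper-catalysed Grignard opening of the epoxide at its unsubstituted carbon is much faster than displacement of chloride, so the stereocentre of 2 passes unchanged into chlorohydrin 5, and the intramolecular Williamson ring closure at the achiral CH2Cl carbon then gives (S)-6 without any bond to the stereocentre being broken.

Step 2
Reactants: 6 (S)-2-[3,5-bis(benzyloxy)benzyl]oxirane; 7 allylmagnesium bromide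
Product: 9 (R)-1-[3,5-bis(benzyloxy)phenyl]hex-5-en-2-yl acetate, via bromomagnesium alkoxide 8 (not isolated)
Conditions: 7 (1.0 M in Et2O, 1.3 equiv), CuI (10 mol %), THF, −30 → 0 °C; then Ac2O (3 equiv), DMAP (10 mol %), 0 °C → rt; cold 1 M HCl work-up
Reagents that add atoms: acetic anhydride CC(=O)OC(C)=O
Why: SN2 opening of the terminal epoxide by the allyl Grignard reagent at the CH2 terminus leaves the carbinol carbon untouched (it is now C2 with R configuration), and the magnesium alkoxide is acetylated in the same flask by DMAP-catalysed nucleophilic acyl substitution.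

Step 3
Reactants: 10 hexanoyl chloride
Product: 12 1-bromoheptan-2-one, via 1-diazoheptan-2-one 11 (not isolated)
Conditions: TMSCHN2 (2 M in hexanes, 2 equiv), MeCN–THF 1:1, 0 °C → rt; then 48% aq HBr, 0 °C
Reagents that add atoms: (trimethylsilyl)diazomethane C[Si](C)(C)C=[N+]=[N-]; hydrogen bromide Br
Why: Acylation of the diazoalkane carbon by the acid chloride with loss of the silyl group (Arndt–Eistert-type diazoketone formation), then protonation and SN2 displacement of N2 by bromide, gives the bromomethyl ketone with unambiguous regiochemistry and no stereocentre involved.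

Step 4
Reactants: 9 (R)-1-[3,5-bis(benzyloxy)phenyl]hex-5-en-2-yl acetate; 12 1-bromoheptan-2-one
Product: 15 (R)-1-[3,5-bis(benzyloxy)phenyl]-8-oxotridecan-2-yl acetate, via B-alkyl-9-BBN 13 (not isolated), via enol borinate 14 (not isolated)
Conditions: 9-BBN (0.5 M in THF, 1.0 equiv), 0 °C → rt, 3 h; then 12 (1.1 equiv), potassium 2,6-di-tert-butylphenoxide (1.1 equiv, made from 2,6-di-tert-butylphenol and KOtBu in THF) added dropwise, 0 °C → rt; H2O work-up
Reagents that add atoms: none
Why: This is the Brown α-alkylation of an α-bromo ketone with a B-alkyl-9-BBN, in which anti-Markovnikov hydroboration places boron on C6, the hindered phenoxide (too bulky to bind boron) deprotonates 12 at the CHBr carbon, the bromo enolate adds to boron and the primary alkyl group shifts from boron to carbon with loss of bromide (1,2-metallate rearrangement) so that the ketone α-carbon reacts as an enolonium equivalent, and protonolysis of enol borinate 14 by the liberated phenol gives 15 with the remote acetate stereocentre untouched.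

Step 5
Reactants: 15 (R)-1-[3,5-bis(benzyloxy)phenyl]-8-oxotridecan-2-yl acetate
Product: 16 (R)-1-(3,5-dihydroxyphenyl)-8-oxotridecan-2-yl acetate (CNP0213461.1)
Conditions: H2 (1 atm), 10% Pd/C, EtOAc, rt
Reagents that add atoms: none
Why: Catalytic hydrogenolysis cleaves the two aryl benzyl ethers while the dialkyl ketone, the secondary acetate (homobenzylic, so not prone to hydrogenolysis) and the stereocentre are inert under these conditions.

## Compound list

1 | 1-bromo-3,5-bis(benzyloxy)benzene | Brc1cc(OCc2ccccc2)cc(OCc2ccccc2)c1 | starting material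
2 | (S)-epichlorohydrin | ClC[C@@H]1CO1 | starting material
3 | [3,5-bis(benzyloxy)phenyl]magnesium bromide | Br[Mg]c1cc(OCc2ccccc2)cc(OCc2ccccc2)c1 | intermediate
4 | bromomagnesium (S)-1-[3,5-bis(benzyloxy)phenyl]-3-chloropropan-2-olate | ClC[C@@H](O[Mg]Br)Cc1cc(OCc2ccccc2)cc(OCc2ccccc2)c1 | intermediate
5 | (S)-1-[3,5-bis(benzyloxy)phenyl]-3-chloropropan-2-ol | ClC[C@@H](O)Cc1cc(OCc2ccccc2)cc(OCc2ccccc2)c1 | intermediate
6 | (S)-2-[3,5-bis(benzyloxy)benzyl]oxirane | C([C@H]1CO1)c1cc(OCc2ccccc2)cc(OCc2ccccc2)c1 | intermediate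
7 | allylmagnesium bromide | C=CC[Mg]Br | starting material
8 | bromomagnesium (R)-1-[3,5-bis(benzyloxy)phenyl]hex-5-en-2-olate | C=CCC[C@H](Cc1cc(OCc2ccccc2)cc(OCc2ccccc2)c1)O[Mg]Br | intermediate
9 | (R)-1-[3,5-bis(benzyloxy)phenyl]hex-5-en-2-yl acetate | C=CCC[C@H](Cc1cc(OCc2ccccc2)cc(OCc2ccccc2)c1)OC(C)=O | intermediate
10 | hexanoyl chloride | CCCCCC(Cl)=O | starting material
11 | 1-diazoheptan-2-one | CCCCCC(=O)C=[N+]=[N-] | intermediate
12 | 1-bromoheptan-2-one | CCCCCC(=O)CBr | intermediate
13 | (R)-1-[3,5-bis(benzyloxy)phenyl]-6-(9-borabicyclo[3.3.1]nonan-9-yl)hexan-2-yl acetate | B1(C2CCCC1CCC2)CCCC[C@H](Cc1cc(OCc2ccccc2)cc(OCc2ccccc2)c1)OC(C)=O | intermediate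
14 | (R)-1-[3,5-bis(benzyloxy)phenyl]-8-[(9-borabicyclo[3.3.1]nonan-9-yl)oxy]tridec-7-en-2-yl acetate (E/Z mixture) | CCCCCC(OB1C2CCCC1CCC2)=CCCCC[C@H](Cc1cc(OCc2ccccc2)cc(OCc2ccccc2)c1)OC(C)=O | intermediate
15 | (R)-1-[3,5-bis(benzyloxy)phenyl]-8-oxotridecan-2-yl acetate | CCCCCC(=O)CCCCC[C@H](Cc1cc(OCc2ccccc2)cc(OCc2ccccc2)c1)OC(C)=O | intermediate
16 | (R)-1-(3,5-dihydroxyphenyl)-8-oxotridecan-2-yl acetate | CCCCCC(=O)CCCCC[C@H](Cc1cc(O)cc(O)c1)OC(C)=O | target

## Step count and risks

Total step count: 5. Longest linear sequence: 4 steps (steps 1, 2, 4, 5); step 3 is a one-step branch.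

**Step 4 (most likely to fail).** The boron ate-complex alkylation can fail through self-condensation of 12 under base, competing migration of the bicyclic B–C bond, or base attack on the acetate. The fallback sets out from 9 and 12 and comes back at 15. It keeps the C6–C7 bond and the enolonium-type polarity but forms the bond by radical group transfer. Treat 12 with EtOCS2K (acetone, 0 °C) to give O-ethyl S-(2-oxoheptyl) carbonodithioate F1. Add its electrophilic α-keto radical to the terminal alkene of 9 (dilauroyl peroxide in portions, 1,2-dichloroethane, reflux). This gives (2R)-1-[3,5-bis(benzyloxy)phenyl]-5-[(ethoxycarbonothioyl)sulfanyl]-8-oxotridecan-2-yl acetate F2 as a mixture of C5 epimers. Reductive removal of the xanthate (Bu3SnH, AIBN, toluene, 80 °C) gives 15, and step 5 follows unchanged.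

**Step 1.** The ambident electrophile 2 can erode ee through direct chloride displacement, or give bis-arylation. The fallback sets out from 1 and comes back at 6. It replaces the chiral-pool source by a catalytic resolution. Quench Grignard reagent 3 with allyl bromide (CuI cat., THF, 0 °C) to give 1-allyl-3,5-bis(benzyloxy)benzene F3. Epoxidise with mCPBA (CH2Cl2, 0 °C → rt) to rac-2-[3,5-bis(benzyloxy)benzyl]oxirane F4. Resolve by Jacobsen hydrolytic kinetic resolution with (S,S)-(salen)Co(OAc) (trivalent cobalt, 0.5 mol %), 0.55 equiv H2O, THF, rt. This hydrolyses the (R)-epoxide to (R)-3-[3,5-bis(benzyloxy)phenyl]propane-1,2-diol F5 and leaves 6. The catalyst enantiomer is assigned from the usual sense of this resolution for alkyl-substituted terminal epoxides and should be confirmed on a small scale.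

**Step 2.** MgBr2-induced halohydrin formation or rearrangement of 6 can compete, and acetylation of the magnesium alkoxide may be incomplete. The fallback sets out from 1 (through its Grignard reagent 3) and comes back at 9. It reverses the order of bond formation. Open commercial (R)-1,2-epoxyhex-5-ene (dearer than 2) with 3 (CuI cat., THF, −30 → 0 °C) to give alkoxide 8. Work up with cold 1 M HCl to isolate (R)-1-[3,5-bis(benzyloxy)phenyl]hex-5-en-2-ol F6. Acetylate separately (Ac2O, pyridine, DMAP, CH2Cl2, rt) to give 9.

## Further compounds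

F1 | step 4 | O-ethyl S-(2-oxoheptyl) carbonodithioate | CCCCCC(=O)CSC(=S)OCC
F2 | step 4 | (2R)-1-[3,5-bis(benzyloxy)phenyl]-5-[(ethoxycarbonothioyl)sulfanyl]-8-oxotridecan-2-yl acetate (C5 epimers) | CCCCCC(=O)CCC(SC(=S)OCC)CC[C@H](Cc1cc(OCc2ccccc2)cc(OCc2ccccc2)c1)OC(C)=O
F3 | step 1 | 1-allyl-3,5-bis(benzyloxy)benzene | C=CCc1cc(OCc2ccccc2)cc(OCc2ccccc2)c1
F4 | step 1 | rac-2-[3,5-bis(benzyloxy)benzyl]oxirane | C(C1CO1)c1cc(OCc2ccccc2)cc(OCc2ccccc2)c1
F5 | step 1 | (R)-3-[3,5-bis(benzyloxy)phenyl]propane-1,2-diol | OC[C@H](O)Cc1cc(OCc2ccccc2)cc(OCc2ccccc2)c1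
F6 | step 2 | (R)-1-[3,5-bis(benzyloxy)phenyl]hex-5-en-2-ol | C=CCC[C@H](Cc1cc(OCc2ccccc2)cc(OCc2ccccc2)c1)O
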